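**Retrosynthetic overview**

1. Target ⇒ (fluoride desilylation with tautomerization; ortho-oxidation at C-5') ⇒ a ring B phenol: a 2-prenyl-3-silyloxyphenol that carries the (3R)-chromanyl group para to the free hydroxyl.
2. Ring B ⇒ benzannulation of a vinylketene (from an α-diazo vinyl ketone by Wolff rearrangement) with a prenyl-substituted siloxyalkyne; the ring closes by a 6π electrocyclization that joins C-4' (the carbon that keeps the hydroxyl) to C-5' (the later quinone carbonyl carbon).
3. Enabling feature: in ring B, O-2' and O-4' stand 1,3 across the prenylated C-3' (an ynol ether C-2'/C-3' plus a ketene carbon C-4'); C-1' bears the chroman (the ketene α-carbon); C-6' and C-5' come from a vinyl group, and the C-5' carbonyl lies ortho to the C-4' hydroxyl, so oxidation can add it.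
4. Diazo ketone ⇒ chroman-3-ylacetic Weinreb amide ⇒ Mitsunobu closure of pyran ring C (O-1 to C-2) ⇒ β-benzyl-γ-butyrolactone ⇒ asymmetric hydrogenation of a Stobbe half-ester (sets C-3) ⇒ C-prenylated 2,4,6-trihydroxybenzaldehyde.
5. Ring order: ring A is bought, ring C is closed second, ring B is built last in the key step.

Key step: step 14

Remark on the chemistry (assumption): atom numbers follow isoflavan usage (chroman O-1 to C-8a for rings A and C, primed numbers for ring B, C-1' bonded to C-3); the target stereocenter C-3 is R. Abbreviations in names: prenyl = 3-methylbut-2-en-1-yl; MOM = methoxymethyl; TIPS = tri(propan-2-yl)silyl; Chr = (3R)-5-methoxy-6-prenyl-7-(TIPS-oxy)-3,4-dihydro-2H-chromen-3-yl.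

**Route**

Step 1
Reactants: 1 2,4,6-trihydroxybenzaldehyde; 2 1-bromo-3-methylbut-2-ene (prenyl bromide)
Product: 3 2,4,6-trihydroxy-3-prenylbenzaldehyde
Conditions: DBU, THF, 0 °C to rt
Reagents that add atoms: none
Why: C-alkylation of the phloroglucinol-type phenoxide (C-prenylation) should take place at one of the two equivalent ring CH positions that lie between two oxygens, so only one mono-C-prenyl regioisomer can form.

Step 2
Reactants: 3 2,4,6-trihydroxy-3-prenylbenzaldehyde
Product: 4 2-hydroxy-4,6-bis(methoxymethoxy)-3-prenylbenzaldehyde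
Conditions: MOMCl, i-Pr2NEt, CH2Cl2, 0 °C
Reagents that add atoms: chloromethyl methyl ether, COCCl
Why: Williamson-type acetal formation should take the most acidic, non-chelated 4-OH and then the less hindered 6-OH, while the 2-OH, pressed by the neighbouring prenyl group into a strong hydrogen bond with the formyl oxygen, stays free.

Step 3
Reactants: 4 2-hydroxy-4,6-bis(methoxymethoxy)-3-prenylbenzaldehyde
Product: 5 2-methoxy-4,6-bis(methoxymethoxy)-3-prenylbenzaldehyde
Conditions: MeI, K2CO3, DMF, 40 °C
Reagents that add atoms: iodomethane, CI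
Why: Williamson O-methylation of the remaining chelated phenol fixes the methoxy group between the formyl carbon and the prenyl carbon, as ring A of the target requires.

Step 4
Reactants: 5 2-methoxy-4,6-bis(methoxymethoxy)-3-prenylbenzaldehyde; 6 dimethyl succinate
Product: 7 (3E)-3-(methoxycarbonyl)-4-[2-methoxy-4,6-bis(methoxymethoxy)-3-prenylphenyl]but-3-enoic acid
Conditions: KOt-Bu, t-BuOH, reflux; then aq. HCl
Reagents that add atoms: none
Why: Stobbe condensation: the succinate enolate adds to the aldehyde, the aldolate lactonizes and base opens the lactone to the alkylidene half-ester with the free acid on the CH2 arm; MOM ethers and the prenyl group tolerate tert-butoxide.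

Step 5
Reactants: 7 (3E)-3-(methoxycarbonyl)-4-[2-methoxy-4,6-bis(methoxymethoxy)-3-prenylphenyl]but-3-enoic acid
Product: 8 (3R)-3-(methoxycarbonyl)-4-[2-methoxy-4,6-bis(methoxymethoxy)-3-prenylphenyl]butanoic acid
Conditions: H2 (5 bar), [Rh(cod)((S,S)-Et-DuPhos)]BF4 (cat.; ligand = 1,2-bis[(2S,5S)-2,5-diethylphospholan-1-yl]benzene), NaOMe (cat.), MeOH, rt
Reagents that add atoms: none
Why: Rhodium-bisphospholane asymmetric hydrogenation of an itaconate-type half-ester: carboxylate and alkene chelate rhodium and the C2-symmetric ligand selects the alkene face, so the stereocenter (the future C-3) is set under catalyst control, the (S,S) ligand being expected by analogy with benzylidenesuccinate half-esters to give the R acid from either alkene isomer, while the non-coordinating prenyl alkene should survive.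

Step 6
Reactants: 8 (3R)-3-(methoxycarbonyl)-4-[2-methoxy-4,6-bis(methoxymethoxy)-3-prenylphenyl]butanoic acid
Product: 10 (4R)-4-{[4,6-dihydroxy-2-methoxy-3-prenylphenyl]methyl}oxolan-2-one, via hydroxy acid 9 (not isolated)
Conditions: LiBH4, THF, 0 °C to rt; then 2 M HCl, MeOH, 40 °C
Reagents that add atoms: none
Why: Chemoselective ester reduction (LiBH4 reduces the ester but not the lithium carboxylate) followed by acid-catalysed lactonization and cleavage of both MOM acetals; the stereocenter is not touched.

Step 7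
Reactants: 10 (4R)-4-{[4,6-dihydroxy-2-methoxy-3-prenylphenyl]methyl}oxolan-2-one
Product: 11 (3R)-4-[4,6-dihydroxy-2-methoxy-3-prenylphenyl]-3-(hydroxymethyl)-N-methoxy-N-methylbutanamide
Conditions: MeNHOMe·HCl, AlMe3 (excess), CH2Cl2, 0 °C to rt; aq. sodium potassium tartrate; crude product used at once
Reagents that add atoms: N,O-dimethylhydroxylamine hydrochloride, CNOC.Cl
Why: Weinreb aminolysis of the lactone by the aluminium amide opens the ring to the γ-hydroxy N-methoxy-N-methylamide, the phenols being held as aluminium phenoxides until work-up.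

Step 8
Reactants: 11 (3R)-4-[4,6-dihydroxy-2-methoxy-3-prenylphenyl]-3-(hydroxymethyl)-N-methoxy-N-methylbutanamide
Product: 12 2-[(3R)-7-hydroxy-5-methoxy-6-prenyl-3,4-dihydro-2H-chromen-3-yl]-N-methoxy-N-methylacetamide
Conditions: PPh3, DIAD, THF (dilute), 0 °C to rt
Reagents that add atoms: none
Why: Intramolecular Mitsunobu etherification: only the phenol ortho to the side chain can reach the activated primary carbon (6-exo-tet), which closes pyran ring C, and the stereocenter, one carbon away from the reacting centre, is retained.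

Step 9
Reactants: 12 2-[(3R)-7-hydroxy-5-methoxy-6-prenyl-3,4-dihydro-2H-chromen-3-yl]-N-methoxy-N-methylacetamide
Product: 13 2-Chr-N-methoxy-N-methylacetamide
Conditions: TIPSCl, imidazole, DMF, rt
Reagents that add atoms: chlorotri(propan-2-yl)silane, CC(C)[Si](Cl)(C(C)C)C(C)C
Why: Silylation of the remaining phenol gives a fluoride-labile aryl silyl ether that should survive the Grignard reagent, the amide base, irradiation and the later oxidation.

Step 10
Reactants: 13 2-Chr-N-methoxy-N-methylacetamide
Product: 14 1-Chr-but-3-en-2-one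
Conditions: CH2=CHMgBr, THF, −20 to 0 °C; inverse quench into cold 1 M HCl
Reagents that add atoms: vinylmagnesium bromide, C=C[Mg]Br
Why: Weinreb ketone synthesis: the chelated tetrahedral intermediate prevents over-addition, and the inverse acidic quench keeps the released amine from adding to the enone.

Step 11
Reactants: 14 1-Chr-but-3-en-2-one
Product: 16 1-Chr-1-diazobut-3-en-2-one, via trifluoroacetyl diketone 15 (not isolated)
Conditions: LiN(SiMe3)2, THF, −78 °C; CF3CO2CH2CF3, −78 °C; then MsN3, Et3N, H2O, MeCN, rt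
Reagents that add atoms: methanesulfonyl azide, CS(=O)(=O)N=[N+]=[N-]; 2,2,2-trifluoroethyl trifluoroacetate (for 15 only), O=C(OCC(F)(F)F)C(F)(F)F
Why: Detrifluoroacetylative diazo transfer (a Regitz-type deacylative diazo transfer): the kinetic α'-enolate is C-trifluoroacetylated and the 1,3-diketone takes the diazo group from MsN3 with loss of the trifluoroacetyl group, which places the diazo carbon next to C-3 without touching that stereocenter.

Step 12
Reactants: 17 ethynylmagnesium bromide; 2 1-bromo-3-methylbut-2-ene (prenyl bromide)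
Product: 18 5-methylhex-4-en-1-yne
Conditions: CuBr·SMe2 (cat.), THF, 0 °C to rt
Reagents that add atoms: none
Why: Copper-catalysed coupling of the alkynyl Grignard reagent with the allylic bromide should occur at the primary carbon (SN2) and give the skipped enyne.

Step 13
Reactants: 18 5-methylhex-4-en-1-yne
Product: 20 triisopropyl[(5-methylhex-4-en-1-yn-1-yl)oxy]silane, via lithium ynolate 19 (not isolated)
Conditions: n-BuLi, THF, −78 °C; LiOOt-Bu (from t-BuOOH and LiN(SiMe3)2), −78 to 0 °C; then TIPSOTf, −78 to 0 °C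
Reagents that add atoms: tert-butyl hydroperoxide, CC(C)(C)OO; tri(propan-2-yl)silyl trifluoromethanesulfonate, CC(C)[Si](OS(=O)(=O)C(F)(F)F)(C(C)C)C(C)C
Why: Electrophilic oxygen transfer from lithium tert-butyl peroxide to the lithium acetylide gives the lithium ynolate, which the bulky silyl triflate traps on oxygen to give the siloxyalkyne.

Step 14
Reactants: 16 1-Chr-1-diazobut-3-en-2-one; 20 triisopropyl[(5-methylhex-4-en-1-yn-1-yl)oxy]silane
Product: 25 4-Chr-2-prenyl-3-(TIPS-oxy)phenol, via vinylketene 21 (not isolated), via vinylcyclobutenone 22 (not isolated), via dienylketene 23 (not isolated), via cyclohexadienone 24 (not isolated)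
Conditions: 20 (1.5 equiv), hν (300 nm, Pyrex), ClCH2CH2Cl, rt; then 80 °C in the dark
Reagents that add atoms: none
Why: Irradiation expels N2 from 16 and the vinyl group migrates to the diazo carbon (photochemical Wolff rearrangement) to give vinylketene 21, whose carbonyl carbon is attacked by the nucleophilic prenyl-bearing carbon of siloxyalkyne 20 in a regiospecific [2+2] cycloaddition to cyclobutenone 22, and on heating 22 opens by 4π electrocyclic ring opening to dienylketene 23, which closes and enolizes to phenol 25. The closest known reaction type is the Danheiser benzannulation in its diazo ketone form with a siloxyalkyne. Ring B closes by a thermal disrotatory 6π electrocyclization of the (Z)-dienylketene that joins the ketene carbon (C-4') to the CH2 terminus of the former vinyl group (C-5') and gives dienone 24, while the four-membered ring of 22 is closed by the [2+2] step and opened again in the same flask. No new stereocenter survives: the quaternary carbon of 22 forms as both epimers, which converge on the same planar ring B, and C-3 of the chroman is a non-enolizable spectator that keeps its R configuration. The step needs (a) regiocontrol, secured by the polarization of the ynol ether, which puts prenyl ortho to the new hydroxyl and the silyloxy group between prenyl and the chromanyl carbon, (b) a dienylketene with the vinyl group cis to the ketene, reached because ring opening of 22 is reversible and only that isomer is drained by cyclization, and (c) vinyl migration ahead of a 1,2-hydrogen shift from C-3, favoured by direct irradiation of the s-Z conformer and by the high migratory aptitude of the vinyl group.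

Step 15
Reactants: 25 4-Chr-2-prenyl-3-(TIPS-oxy)phenol
Product: 26 5-Chr-3-prenyl-4-(TIPS-oxy)cyclohexa-3,5-diene-1,2-dione
Conditions: (KO3S)2NO (Fremy's salt), KH2PO4 buffer, acetone–H2O, 0 °C to rt
Reagents that add atoms: potassium nitrosodisulfonate, [K+].[K+].[O-]S(=O)(=O)N([O])S(=O)(=O)[O-]
Why: Teuber oxidation: the nitroxyl radical abstracts the phenolic hydrogen and oxygenates the phenoxyl radical at the only free ortho position (the para carbon and the other ortho carbon are substituted), giving an ortho-quinone that is stabilized as a vinylogous silyl ester, while the silylated ring A phenol is inert.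

Step 16
Reactants: 26 5-Chr-3-prenyl-4-(TIPS-oxy)cyclohexa-3,5-diene-1,2-dione
Product: 27 2-hydroxy-5-[(3R)-7-hydroxy-5-methoxy-6-prenyl-3,4-dihydro-2H-chromen-3-yl]-3-prenylcyclohexa-2,5-diene-1,4-dione
Conditions: Bu4NF, AcOH, THF, 0 °C; then dilute aq. citric acid
Reagents that add atoms: none
Why: Fluoride-mediated desilylation cleaves the aryl silyl ether and the vinylogous silyl ester, and the freed 4-hydroxy-ortho-quinone tautomerizes to the more stable 2-hydroxy-para-quinone, which is the target with C-3 unchanged.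

**Compound list**

1 | 2,4,6-trihydroxybenzaldehyde | O=Cc1c(O)cc(O)cc1O | starting material
2 | 1-bromo-3-methylbut-2-ene (prenyl bromide) | CC(C)=CCBr | starting material
3 | 2,4,6-trihydroxy-3-prenylbenzaldehyde | O=Cc1c(O)cc(O)c(CC=C(C)C)c1O | intermediate
4 | 2-hydroxy-4,6-bis(methoxymethoxy)-3-prenylbenzaldehyde | O=Cc1c(OCOC)cc(OCOC)c(CC=C(C)C)c1O | intermediate
5 | 2-methoxy-4,6-bis(methoxymethoxy)-3-prenylbenzaldehyde | O=Cc1c(OCOC)cc(OCOC)c(CC=C(C)C)c1OC | intermediate
6 | dimethyl succinate | COC(=O)CCC(=O)OC | starting material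
7 | (3E)-3-(methoxycarbonyl)-4-[2-methoxy-4,6-bis(methoxymethoxy)-3-prenylphenyl]but-3-enoic acid | COCOc1cc(OCOC)c(CC=C(C)C)c(OC)c1/C=C(\CC(=O)O)C(=O)OC | intermediate
8 | (3R)-3-(methoxycarbonyl)-4-[2-methoxy-4,6-bis(methoxymethoxy)-3-prenylphenyl]butanoic acid | COCOc1cc(OCOC)c(CC=C(C)C)c(OC)c1C[C@H](CC(=O)O)C(=O)OC | intermediate
9 | (3R)-3-(hydroxymethyl)-4-[2-methoxy-4,6-bis(methoxymethoxy)-3-prenylphenyl]butanoic acid (hydroxy acid) | COCOc1cc(OCOC)c(CC=C(C)C)c(OC)c1C[C@H](CC(=O)O)CO | intermediate
10 | (4R)-4-{[4,6-dihydroxy-2-methoxy-3-prenylphenyl]methyl}oxolan-2-one | Oc1cc(O)c(CC=C(C)C)c(OC)c1C[C@@H]1CC(=O)OC1 | intermediate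
11 | (3R)-4-[4,6-dihydroxy-2-methoxy-3-prenylphenyl]-3-(hydroxymethyl)-N-methoxy-N-methylbutanamide | Oc1cc(O)c(CC=C(C)C)c(OC)c1C[C@H](CC(=O)N(C)OC)CO | intermediate
12 | 2-[(3R)-7-hydroxy-5-methoxy-6-prenyl-3,4-dihydro-2H-chromen-3-yl]-N-methoxy-N-methylacetamide | COc1c(CC=C(C)C)c(O)cc2c1C[C@H](CC(=O)N(C)OC)CO2 | intermediate
13 | 2-Chr-N-methoxy-N-methylacetamide | COc1c(CC=C(C)C)c(O[Si](C(C)C)(C(C)C)C(C)C)cc2c1C[C@H](CC(=O)N(C)OC)CO2 | intermediate
14 | 1-Chr-but-3-en-2-one | COc1c(CC=C(C)C)c(O[Si](C(C)C)(C(C)C)C(C)C)cc2c1C[C@H](CC(=O)C=C)CO2 | intermediate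
15 | 3-Chr-1,1,1-trifluorohex-5-ene-2,4-dione (trifluoroacetyl diketone; both configurations at the chain carbon) | COc1c(CC=C(C)C)c(O[Si](C(C)C)(C(C)C)C(C)C)cc2c1C[C@H](C(C(=O)C=C)C(=O)C(F)(F)F)CO2 | intermediate
16 | 1-Chr-1-diazobut-3-en-2-one | COc1c(CC=C(C)C)c(O[Si](C(C)C)(C(C)C)C(C)C)cc2c1C[C@H](C(=[N+]=[N-])C(=O)C=C)CO2 | intermediate
17 | ethynylmagnesium bromide | C#C[Mg]Br | starting material
18 | 5-methylhex-4-en-1-yne | CC(C)=CCC#C | intermediate
19 | lithium 5-methylhex-4-en-1-yn-1-olate (lithium ynolate) | [Li+].[O-]C#CCC=C(C)C | intermediate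
20 | triisopropyl[(5-methylhex-4-en-1-yn-1-yl)oxy]silane | CC(C)=CCC#CO[Si](C(C)C)(C(C)C)C(C)C | intermediate
21 | 2-Chr-buta-1,3-dien-1-one (vinylketene) | COc1c(CC=C(C)C)c(O[Si](C(C)C)(C(C)C)C(C)C)cc2c1C[C@H](C(C=C)=C=O)CO2 | intermediate
22 | 4-Chr-4-ethenyl-2-prenyl-3-(TIPS-oxy)cyclobut-2-en-1-one (vinylcyclobutenone; both configurations at C-4 of the four-membered ring) | COc1c(CC=C(C)C)c(O[Si](C(C)C)(C(C)C)C(C)C)cc2c1C[C@H](C1(C=C)C(=O)C(CC=C(C)C)=C1O[Si](C(C)C)(C(C)C)C(C)C)CO2 | intermediate
23 | (3Z)-4-Chr-2-prenyl-3-(TIPS-oxy)hexa-1,3,5-trien-1-one (dienylketene) | COc1c(CC=C(C)C)c(O[Si](C(C)C)(C(C)C)C(C)C)cc2c1C[C@H](C(/C=C)=C(O[Si](C(C)C)(C(C)C)C(C)C)/C(CC=C(C)C)=C=O)CO2 | intermediate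
24 | 4-Chr-2-prenyl-3-(TIPS-oxy)cyclohexa-2,4-dien-1-one (cyclohexadienone) | COc1c(CC=C(C)C)c(O[Si](C(C)C)(C(C)C)C(C)C)cc2c1C[C@H](C1=CCC(=O)C(CC=C(C)C)=C1O[Si](C(C)C)(C(C)C)C(C)C)CO2 | intermediate
25 | 4-Chr-2-prenyl-3-(TIPS-oxy)phenol | COc1c(CC=C(C)C)c(O[Si](C(C)C)(C(C)C)C(C)C)cc2c1C[C@H](c1ccc(O)c(CC=C(C)C)c1O[Si](C(C)C)(C(C)C)C(C)C)CO2 | intermediate
26 | 5-Chr-3-prenyl-4-(TIPS-oxy)cyclohexa-3,5-diene-1,2-dione | COc1c(CC=C(C)C)c(O[Si](C(C)C)(C(C)C)C(C)C)cc2c1C[C@H](C1=CC(=O)C(=O)C(CC=C(C)C)=C1O[Si](C(C)C)(C(C)C)C(C)C)CO2 | intermediate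
27 | 2-hydroxy-5-[(3R)-7-hydroxy-5-methoxy-6-prenyl-3,4-dihydro-2H-chromen-3-yl]-3-prenylcyclohexa-2,5-diene-1,4-dione | COc1c(CC=C(C)C)c(O)cc2c1C[C@H](C1=CC(=O)C(O)=C(CC=C(C)C)C1=O)CO2 | target

**Step count and risks**

Total step count: 16. Longest linear sequence: 14 (steps 1 to 11, then 14 to 16); steps 12 and 13 make the siloxyalkyne separately.

Most likely to fail, step 14: after loss of N2 the acyl carbene (reached mainly from the s-E conformer of the disubstituted diazo ketone) may undergo a 1,2-hydrogen shift from C-3 instead of vinyl migration, which consumes material and erases the stereocenter in that portion; photodegradation of the electron-rich arenes is a second drain. The fallback sets out from 13 and comes back at 25; it generates the same vinylketene 21 without a carbene, by thermal 4π ring opening of a cyclobutenone (the thermal cyclobutenone form of the same benzannulation). Reduction of 13 with i-Bu2AlH should give aldehyde F1, Pinnick oxidation (NaClO2, NaH2PO4, 2-methylbut-2-ene in large excess) acid F2, and (COCl)2 acid chloride F3. Et3N in ethyl vinyl ether should dehydrochlorinate F3 to alkylketene F4, which adds to the enol ether in a [2+2] cycloaddition (ketene carbonyl carbon to the CH2 terminus) to give 3-ethoxycyclobutanone F5. Acid-catalysed loss of ethanol through the more substituted enol (cat. TsOH) should give cyclobutenone F6, and heating F6 with 20 in toluene at 80 to 110 °C should pass through 21, 22, 23 and 24 to 25.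

Second, step 11: the lithium enolate, the amide base or the sulfonamide anion may add in conjugate fashion to the unsubstituted vinyl ketone, so that oligomerization outruns C-trifluoroacetylation. The fallback sets out from 13 and comes back at 26; it carries the enone as a vinylogous ester, a poor Michael acceptor and a standard substrate for kinetic α'-enolization. Addition of (Z)-2-ethoxyvinyllithium (from (Z)-1-bromo-2-ethoxyethene and t-BuLi) to 13 should give β-ethoxy enone F7 (E after work-up; the geometry is immaterial). The same trifluoroacetylation and diazo transfer should give diazo ketone F8, and irradiation of F8 with 20 followed by heating should give, by the same Wolff, [2+2], 4π and 6π sequence, ethoxyphenol F9, in which C-5' already carries oxygen. Dealkylative periodate oxidation of this ortho-alkoxyphenol (NaIO4, aq. MeOH) should then give 26 with loss of ethanol.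

Third, step 15: hydrogen abstraction from the hindered phenol may be slow, the phenoxyl radical may couple at the substituted para carbon C-1' instead of C-5', or the vinylogous silyl ester may hydrolyse in the aqueous medium and over-oxidize. The fallback sets out from 25 and comes back at 27; it reverses the last two operations and delivers the oxygen para to a free phenol instead of ortho. Bu4NF with AcOH should remove both silyl groups from 25 to give triol F10. Co(salen) (divalent cobalt) under O2 in DMF oxidizes phenols with a free para position to para-quinones; in F10 only the 2'-hydroxyl has one (C-5'), the ring A hydroxyl being para-blocked by C-4a, so 27 should form directly.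

Further compounds
F1 | step 14 | 2-Chr-acetaldehyde | COc1c(CC=C(C)C)c(O[Si](C(C)C)(C(C)C)C(C)C)cc2c1C[C@H](CC=O)CO2
F2 | step 14 | 2-Chr-acetic acid | COc1c(CC=C(C)C)c(O[Si](C(C)C)(C(C)C)C(C)C)cc2c1C[C@H](CC(=O)O)CO2
F3 | step 14 | 2-Chr-acetyl chloride | COc1c(CC=C(C)C)c(O[Si](C(C)C)(C(C)C)C(C)C)cc2c1C[C@H](CC(=O)Cl)CO2
F4 | step 14 | 2-Chr-ethen-1-one (alkylketene) | COc1c(CC=C(C)C)c(O[Si](C(C)C)(C(C)C)C(C)C)cc2c1C[C@H](C=C=O)CO2
F5 | step 14 | 2-Chr-3-ethoxycyclobutan-1-one (mixture of ring diastereomers) | COc1c(CC=C(C)C)c(O[Si](C(C)C)(C(C)C)C(C)C)cc2c1C[C@H](C1C(=O)CC1OCC)CO2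
F6 | step 14 | 2-Chr-cyclobut-2-en-1-one | COc1c(CC=C(C)C)c(O[Si](C(C)C)(C(C)C)C(C)C)cc2c1C[C@H](C1=CCC1=O)CO2
F7 | step 11 | (3E)-1-Chr-4-ethoxybut-3-en-2-one | COc1c(CC=C(C)C)c(O[Si](C(C)C)(C(C)C)C(C)C)cc2c1C[C@H](CC(=O)/C=C/OCC)CO2
F8 | step 11 | (3E)-1-Chr-1-diazo-4-ethoxybut-3-en-2-one | COc1c(CC=C(C)C)c(O[Si](C(C)C)(C(C)C)C(C)C)cc2c1C[C@H](C(=[N+]=[N-])C(=O)/C=C/OCC)CO2
F9 | step 11 | 4-Chr-6-ethoxy-2-prenyl-3-(TIPS-oxy)phenol | COc1c(CC=C(C)C)c(O[Si](C(C)C)(C(C)C)C(C)C)cc2c1C[C@H](c1cc(OCC)c(O)c(CC=C(C)C)c1O[Si](C(C)C)(C(C)C)C(C)C)CO2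
F10 | step 15 | 4-[(3R)-7-hydroxy-5-methoxy-6-prenyl-3,4-dihydro-2H-chromen-3-yl]-2-prenylbenzene-1,3-diol | COc1c(CC=C(C)C)c(O)cc2c1C[C@H](c1ccc(O)c(CC=C(C)C)c1O)CO2
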